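The route rests on disconnecting the dihydropyranone ring of the 2,3-dimethylchroman-4-one unit at O1–C8a and at C4–C3. Both bonds are made in one operation from 2-fluoro-4,6-dimethoxybenzaldehyde and (R)-but-3-en-2-ol: alkoxide SNAr at the fluorinated carbon, then carbene-catalysed umpolung of the formyl carbon (future C4) and hydroacylation of the tethered vinyl group, whose terminal CH2 becomes the C3 methyl. The step exploits the ortho relation of ether oxygen O1 and acyl carbon C4 on the benzo ring, and the C3 methyl as a masked alkene terminus. Afterwards C8 is brominated, C6 receives the octanoate chain by asymmetric Michael addition, a verbenone-derived cyclobutylmethylzinc is coupled at C8, and dearomatising prenylation at C8 finishes the target.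

Key step: step 1

Remark: chroman numbering (O1, C2, C3, C4, C4a, C5–C8, C8a) is used for the bicyclic core; the target is drawn as the 5-hydroxy-4,7-dioxo tautomer of its enolised triketone and all such tautomers are treated as one compound; compounds 1, 2, 7, 10 and 17 are taken to be purchasable.

Step 1
Reactants: 1 2-fluoro-4,6-dimethoxybenzaldehyde; 2 (R)-but-3-en-2-ol
Product: 4 (2R,3R)-5,7-dimethoxy-2,3-dimethylchroman-4-one, via ether aldehyde 3 (not isolated)
Conditions: NaH, 1,4-dioxane, 0 → 70 °C; then 2-mesityl-6,7-dihydro-5H-pyrrolo[2,1-c][1,2,4]triazol-2-ium chloride (20 mol %), DBU (40 mol %), 120 °C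
Reagents that add atoms: none
Why: The sodium alkoxide of 2 displaces fluoride at the carbon ortho to the formyl group by addition–elimination (Meisenheimer adduct, carbonyl-activated and sodium-chelated), forming O1–C8a and giving 3; the carbene then adds to the formyl carbon to give the Breslow intermediate, an acyl anion equivalent that adds to the internal carbon of the tethered vinyl group with concerted proton transfer to the terminal CH2, forming C4–C3 and the C3 methyl before the carbene is released. The closest known reactions are the alkoxide SNAr of 2-fluorobenzaldehydes and the carbene-catalysed intramolecular hydroacylation of 2-allyloxybenzaldehydes to 3-methylchroman-4-ones, here telescoped. The dihydropyranone ring closes in the C–C step by 6-exo-trig attack of the nucleophilic acyl carbon on the alkene. C2 is carried unchanged from (R)-2 because its C–O bond is never broken, and the new C3 centre is set under thermodynamic control, DBU equilibrating the ketone through its enol to the trans-2,3-dimethyl (3R) isomer with both methyls pseudo-equatorial. The step needs substitution at C–F only (fluoride is the best leaving group and sits ortho to the formyl group; the methoxy groups are inert), six-membered Markovnikov closure over seven-membered closure (inherent to the carbene mechanism) and no benzoin coupling (suppressed by the two ortho substituents of the aldehyde).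

Step 2
Reactants: 4 (2R,3R)-5,7-dimethoxy-2,3-dimethylchroman-4-one
Product: 5 (2R,3R)-8-bromo-5,7-dimethoxy-2,3-dimethylchroman-4-one
Conditions: NBS, MeCN, 0 °C → rt
Reagents that add atoms: N-bromosuccinimide, O=C1CCC(=O)N1Br
Why: Electrophilic aromatic bromination is expected at C8, which is activated by O1 and the 7-methoxy group (ortho) and the 5-methoxy group (para) and is less encumbered than C6, whose two flanking methoxy groups include the 5-methoxy group that the peri carbonyl turns toward C6.

Step 3
Reactants: 5 (2R,3R)-8-bromo-5,7-dimethoxy-2,3-dimethylchroman-4-one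
Product: 6 (2R,3R)-8-bromo-5,7-dihydroxy-2,3-dimethylchroman-4-one
Conditions: BBr3, CH2Cl2, −78 → 0 °C; aq. NaHCO3
Reagents that add atoms: none
Why: Lewis acid-mediated ether cleavage (bromide SN2 at the O-methyl groups of the boron-bound ethers) should free both phenols, while ring oxygen O1 (a weakly basic vinylogous ester oxygen on a secondary carbon) and the aryl bromide persist and the trans-2,3-dimethyl arrangement is already the thermodynamic one.

Step 4
Reactants: 6 (2R,3R)-8-bromo-5,7-dihydroxy-2,3-dimethylchroman-4-one; 7 (E)-oct-2-enal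
Product: 8 (2R,3R,6S)-10-bromo-5,8-dihydroxy-2,3-dimethyl-6-pentyl-2,3,7,8-tetrahydro-4H,6H-pyrano[3,2-g]chromen-4-one (lactol on the former 7-OH, both anomers)
Conditions: (R)-α,α-diphenylprolinol trimethylsilyl ether (20 mol %), PhCO2H (20 mol %), CH2Cl2/MeCN, 0 °C → rt
Reagents that add atoms: none
Why: Iminium-ion organocatalysis makes 7 an electrophile for Friedel–Crafts-type Michael addition by C6, the only free ring carbon (C8 is blocked by bromine); the (R)-configured CPh2OSiMe3 group shields one face of the (E)-iminium so the aryl carbon adds to the β-carbon from the open face to give the S centre, and hemiacetal formation with the free 7-OH (5-OH stays chelated to the C4 carbonyl) releases the catalyst.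

Step 5
Reactants: 8 the lactol
Product: 9 (2R,3R,6S)-10-bromo-5-hydroxy-2,3-dimethyl-6-pentyl-2,3,6,7-tetrahydro-4H,8H-pyrano[3,2-g]chromene-4,8-dione (lactone)
Conditions: Dess–Martin periodinane, CH2Cl2, 0 °C → rt
Reagents that add atoms: none
Why: Lactol-to-lactone oxidation by the hypervalent iodine reagent; the remaining 5-OH is chelated, the arene has no free position and no alkene is yet present, so no other group should be touched.

Step 6
Reactants: 10 (1S,5S)-(−)-verbenone
Product: 11 (1S,3R)-3-acetyl-2,2-dimethylcyclobutane-1-carboxylic acid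
Conditions: RuCl3 hydrate (2 mol %), NaIO4, EtOAc/MeCN/H2O, rt
Reagents that add atoms: sodium periodate, [Na+].[O-]I(=O)(=O)=O; water, O
Why: Ruthenium tetroxide generated in situ cleaves the enone C=C oxidatively and the resulting α-keto acid loses CO2 on further oxidation, which excises C3 of 10 and leaves both cyclobutane stereocentres untouched (the ring fusion enforces cis).

Step 7
Reactants: 11 (1S,3R)-3-acetyl-2,2-dimethylcyclobutane-1-carboxylic acid
Product: 12 (1S,3S)-2,2-dimethyl-3-(prop-1-en-2-yl)cyclobutane-1-carboxylic acid
Conditions: Ph3PCH3Br, KOtBu, THF, 0 °C → rt; aq. HCl work-up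
Reagents that add atoms: methyltriphenylphosphonium bromide, C[P+](c1ccccc1)(c1ccccc1)c1ccccc1.[Br-]
Why: Wittig methylenation of the methyl ketone (the first equivalent of base only forms the carboxylate) gives the isopropenyl group; the α-stereocentre should hold because olefination is fast at 0 °C and the cis-1,3 arrangement is not disfavoured thermodynamically.

Step 8
Reactants: 12 (1S,3S)-2,2-dimethyl-3-(prop-1-en-2-yl)cyclobutane-1-carboxylic acid
Product: 13 [(1S,3S)-2,2-dimethyl-3-(prop-1-en-2-yl)cyclobutyl]methanol
Conditions: LiAlH4, THF, 0 °C → rt; aq. NaOH work-up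
Reagents that add atoms: none
Why: Hydride reduction of the carboxylic acid to the primary alcohol with LiAlH4, which leaves the isolated alkene and both stereocentres alone.

Step 9
Reactants: 13 [(1S,3S)-2,2-dimethyl-3-(prop-1-en-2-yl)cyclobutyl]methanol
Product: 14 (1S,3S)-1-(iodomethyl)-2,2-dimethyl-3-(prop-1-en-2-yl)cyclobutane
Conditions: I2, PPh3, imidazole, CH2Cl2, 0 °C → rt
Reagents that add atoms: iodine, II
Why: Appel-type iodination in which iodide displaces the alkoxyphosphonium ion by SN2 at the primary carbon, so no cation forms next to the strained ring and the alkene survives.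

Step 10
Reactants: 9 the bromo lactone; 14 (1S,3S)-1-(iodomethyl)-2,2-dimethyl-3-(prop-1-en-2-yl)cyclobutane
Product: 16 (2R,3R,6S)-10-{[(1R,3S)-2,2-dimethyl-3-(prop-1-en-2-yl)cyclobutyl]methyl}-5-hydroxy-2,3-dimethyl-6-pentyl-2,3,6,7-tetrahydro-4H,8H-pyrano[3,2-g]chromene-4,8-dione, via organozinc iodide 15 (not isolated)
Conditions: 14, Zn dust, LiCl, THF, 25 °C; then 9, Pd(OAc)2 (3 mol %), SPhos (6 mol %), THF, 25 → 50 °C, slow addition of 15 (2 equiv)
Reagents that add atoms: none
Why: Negishi coupling in which zinc insertion into the primary C–I bond gives 15, which transmetallates to the arylpalladium bromide formed by oxidative addition of zerovalent palladium to the C10–Br bond of 9, the bulky electron-rich biarylphosphine favouring reductive elimination over β-hydride elimination; organozinc halides tolerate lactone and ketone and react only slowly with the chelated phenol.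

Step 11
Reactants: 16 the coupled lactone; 17 3-methylbut-2-en-1-yl acetate (prenyl acetate)
Product: 19 (3S)-3-[(2R,3R,8R)-8-{[(1R,3S)-2,2-dimethyl-3-(prop-1-en-2-yl)cyclobutyl]methyl}-5-hydroxy-2,3-dimethyl-8-(3-methylbut-2-en-1-yl)-4,7-dioxo-3,4,7,8-tetrahydro-2H-chromen-6-yl]octanoic acid (target), via lithium seco-acid salt 18 (not isolated)
Conditions: LiOH (3.2 equiv), THF/H2O (4:1), 0 °C; then Pd2(dba)3·CHCl3 (2.5 mol %), N,N'-[(1R,2R)-cyclohexane-1,2-diyl]bis[2-(diphenylphosphino)benzamide] (7.5 mol %), 17 (1.2 equiv), 0 °C → rt; then 1 M HCl to pH 3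
Reagents that add atoms: lithium hydroxide, [Li+].[OH-]
Why: Hydroxide opens the aryl lactone to carboxylate 18 and frees the 7-phenoxide, whose ortho carbon C8 attacks the prenyl π-allylpalladium complex at its unsubstituted terminus (Tsuji–Trost allylation with dearomatisation; O-allylation of phenoxide or carboxylate is reversible under palladium and C6 with its branched substituent is more hindered), the new quaternary centre C8 being set by the chiral diphosphine pocket (catalyst control, since the resident stereocentres are remote) with the (R,R)-ligand as the proposed choice for the R configuration, to be exchanged for its enantiomer should the sense prove opposite.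

Compound list
1 | 2-fluoro-4,6-dimethoxybenzaldehyde | COc1cc(F)c(C=O)c(OC)c1 | starting material
2 | (R)-but-3-en-2-ol | C=C[C@@H](C)O | starting material
3 | (R)-2-(but-3-en-2-yloxy)-4,6-dimethoxybenzaldehyde | COc1cc(OC)c(C=O)c(c1)O[C@H](C)C=C | intermediate
4 | (2R,3R)-5,7-dimethoxy-2,3-dimethylchroman-4-one | COc1cc(OC)c2c(c1)O[C@H](C)[C@@H](C)C2=O | intermediate
5 | (2R,3R)-8-bromo-5,7-dimethoxy-2,3-dimethylchroman-4-one | COc1cc(OC)c2c(c1Br)O[C@H](C)[C@@H](C)C2=O | intermediate
6 | (2R,3R)-8-bromo-5,7-dihydroxy-2,3-dimethylchroman-4-one | Oc1cc(O)c2c(c1Br)O[C@H](C)[C@@H](C)C2=O | intermediate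
7 | (E)-oct-2-enal | CCCCC/C=C/C=O | starting material
8 | (2R,3R,6S)-10-bromo-5,8-dihydroxy-2,3-dimethyl-6-pentyl-2,3,7,8-tetrahydro-4H,6H-pyrano[3,2-g]chromen-4-one (lactol, both anomers) | OC1C[C@H](CCCCC)c2c(O)c3c(c(Br)c2O1)O[C@H](C)[C@@H](C)C3=O | intermediate
9 | (2R,3R,6S)-10-bromo-5-hydroxy-2,3-dimethyl-6-pentyl-2,3,6,7-tetrahydro-4H,8H-pyrano[3,2-g]chromene-4,8-dione (lactone) | O=C1C[C@H](CCCCC)c2c(O)c3c(c(Br)c2O1)O[C@H](C)[C@@H](C)C3=O | intermediate
10 | (1S,5S)-(−)-verbenone | CC1=CC(=O)[C@H]2C[C@@H]1C2(C)C | starting material
11 | (1S,3R)-3-acetyl-2,2-dimethylcyclobutane-1-carboxylic acid | CC(=O)[C@@H]1C[C@H](C(=O)O)C1(C)C | intermediate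
12 | (1S,3S)-2,2-dimethyl-3-(prop-1-en-2-yl)cyclobutane-1-carboxylic acid | C=C(C)[C@@H]1C[C@H](C(=O)O)C1(C)C | intermediate
13 | [(1S,3S)-2,2-dimethyl-3-(prop-1-en-2-yl)cyclobutyl]methanol | C=C(C)[C@@H]1C[C@H](CO)C1(C)C | intermediate
14 | (1S,3S)-1-(iodomethyl)-2,2-dimethyl-3-(prop-1-en-2-yl)cyclobutane | C=C(C)[C@@H]1C[C@H](CI)C1(C)C | intermediate
15 | {[(1S,3S)-2,2-dimethyl-3-(prop-1-en-2-yl)cyclobutyl]methyl}zinc iodide | C=C(C)[C@@H]1C[C@H](C[Zn]I)C1(C)C | intermediate
16 | (2R,3R,6S)-10-{[(1R,3S)-2,2-dimethyl-3-(prop-1-en-2-yl)cyclobutyl]methyl}-5-hydroxy-2,3-dimethyl-6-pentyl-2,3,6,7-tetrahydro-4H,8H-pyrano[3,2-g]chromene-4,8-dione | C=C(C)[C@@H]1C[C@H](Cc2c3OC(=O)C[C@H](CCCCC)c3c(O)c3c2O[C@H](C)[C@@H](C)C3=O)C1(C)C | intermediate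
17 | 3-methylbut-2-en-1-yl acetate | CC(C)=CCOC(C)=O | starting material
18 | lithium (3S)-3-[(2R,3R)-8-{[(1R,3S)-2,2-dimethyl-3-(prop-1-en-2-yl)cyclobutyl]methyl}-5,7-dihydroxy-2,3-dimethyl-4-oxochroman-6-yl]octanoate | C=C(C)[C@@H]1C[C@H](Cc2c(O)c([C@@H](CCCCC)CC(=O)[O-])c(O)c3c2O[C@H](C)[C@@H](C)C3=O)C1(C)C.[Li+] | intermediate
19 | (3S)-3-[(2R,3R,8R)-8-{[(1R,3S)-2,2-dimethyl-3-(prop-1-en-2-yl)cyclobutyl]methyl}-5-hydroxy-2,3-dimethyl-8-(3-methylbut-2-en-1-yl)-4,7-dioxo-3,4,7,8-tetrahydro-2H-chromen-6-yl]octanoic acid | C=C(C)[C@@H]1C[C@H](C[C@@]2(CC=C(C)C)C(=O)C([C@@H](CCCCC)CC(=O)O)=C(O)C3=C2O[C@H](C)[C@@H](C)C3=O)C1(C)C | target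

Total step count: 11. Longest linear sequence: 7 steps (steps 1, 2, 3, 4, 5, 10, 11); the cyclobutane branch (steps 6–9) joins at step 10.

Steps most likely to fail

Step 1. Fluoride displacement on the electron-rich ring may be slow, so that hydride transfer from the secondary alkoxide to the aldehyde competes, and prolonged heating with DBU may erode the configuration at C2 by reversible ring-opening of the chromanone. The fallback sets out from 2 and separates the two bond formations. Alcohol 2 is coupled with 2-bromo-4,6-dimethoxybenzaldehyde F1 under copper catalysis (CuI, 3,4,7,8-tetramethyl-1,10-phenanthroline, Cs2CO3, toluene, 100 °C), which leaves the carbinol centre untouched and gives ether aldehyde 3, now isolated. Compound 3 is then cyclised by the same carbene-catalysed hydroacylation at the lowest workable temperature, and the route is rejoined at 4.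

Step 11. The chiral palladium catalyst may discriminate the two faces of C8 poorly, because the resident stereocentres offer no help, and allylation at C6 or on oxygen may compete. The fallback sets out from 16 and uses ion-pairing control instead of a metal–ligand pocket. CsOH·H2O opens the lactone, and the resulting phenoxide is alkylated with prenyl bromide under a chiral phase-transfer catalyst (N-(9-anthracenylmethyl)cinchoninium or -cinchonidinium bromide, toluene/CHCl3, −40 °C); both pseudo-enantiomeric salts are available, and whichever delivers the required C8 configuration is taken. It comes back to the route directly at 19; no new compound arises on this way (entry F0).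

Step 10. Zinc insertion passes through a cyclobutylcarbinyl radical that may open the strained ring before it is captured, and the organozinc may be protonated by the phenol faster than it couples. The fallback sets out from 14 and avoids radicals. Iodine–lithium exchange (t-BuLi, Et2O/pentane, −78 °C) and trapping with 9-methoxy-9-borabicyclo[3.3.1]nonane give lithium B-methoxy-B-{[(1S,3S)-2,2-dimethyl-3-(prop-1-en-2-yl)cyclobutyl]methyl}-9-borabicyclo[3.3.1]nonan-9-uide F2. This borate is used at once in a Suzuki–Miyaura coupling with 9 (PdCl2(dppf), K3PO4, DMF/THF, 60 °C), rejoining the route at 16.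

Further compounds
F1 | step 1 | 2-bromo-4,6-dimethoxybenzaldehyde | COc1cc(Br)c(C=O)c(OC)c1
F0 | step 11 | none | none
F2 | step 10 | lithium B-methoxy-B-{[(1S,3S)-2,2-dimethyl-3-(prop-1-en-2-yl)cyclobutyl]methyl}-9-borabicyclo[3.3.1]nonan-9-uide | [Li+].CO[B-]1(C[C@H]3C[C@@H](C(C)=C)C3(C)C)C2CCCC1CCC2
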